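Substrate stood at 52.4% of its charge after 4.00 h in the south-west run, and I built my estimate for the set-ups below on that reading.

| flask | substrate | partner | remark | time |
|---|---|---|---|---|
| south-west | 11 mM | 7.7 mM | run made earlier |  |
| south-east | 5.5 mM | 7.7 mM | run made earlier |  |
| west | 22 mM | 7.7 mM | run made earlier |  |
| north | 11 mM | 3.9 mM | run made earlier |  |
| spring | 11 mM | 7.70 mM | a single well-mixed tank run continuously and read at steady state, 4.0 h in it on average |  |
| dawn | 11 mM | 7.70 mM | one stirred flow tank at steady state, fed with the mixture as stated, mean residence time 12.0 h |  |
| autumn | 11 mM | 7.70 mM (fed, over 3.20 h) | a stirred flask in which partner is dosed at a steady rate over 3.20 h without added volume, worked up at 4.0 h | 4.0 h |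
| dusk | 11 mM | 7.70 mM | a closed flask charged with all of it at once and left for 4.0 h | 4.0 h |

- south-west (time / h: open intermediate / %, product / %, substrate / %): 1.00: 17.5, 0, 84.1; 2.00: 26.8, 3.4, 69.9; 3.00: 34.2, 7.2, 62.4; 4.00: 32.8, 12.9, 52.4
- south-east (time / h: open intermediate / %, product / %, substrate / %): 0.833: 12.1, 0, 87.4; 1.50: 20.5, 0, 77.7; 2.50: 28.4, 5.8, 65.5; 3.00: 29.4, 6.6, 60.7
- west (time / h: open intermediate / %, product / %, substrate / %): 0.833: 11.9, 0, 87.0; 1.50: 21.4, 1.8, 77.4; 2.50: 28.8, 5.7, 64.4; 3.00: 33.7, 7.7, 60.9
- north (time / h: open intermediate / %, product / %, substrate / %): 0.833: 14.1, 0, 85.9; 1.50: 21.7, 0.1, 79.0; 2.50: 31.8, 2.0, 66.6; 3.00: 35.8, 3.7, 61.7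

(standard deviation of a reading: 1 percentage point)

- amounts and yields of product count idle adduct too
- the stated concentrations are those of everything mixed, before any reaction; amounts are the same in each set-up
- candidate steps: partner -> second intermediate; partner + product <-> idle adduct; open intermediate + second intermediate -> product; substrate <-> open intermediate
- the feed brings no volume worth counting
- the earlier runs were made in a closed, stirred flask

- the set-up with the highest amount of open intermediate at the outlet or at the end, in percent of the substrate put in ("none" if the first two lie within 2 percentage points) (spring / dawn / autumn / dusk / none)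
- amount of open intermediate at the outlet or at the end, in percent of the substrate put in, spring
- amount of open intermediate at the outlet or at the end, in percent of the substrate put in, dawn
- amount of open intermediate at the outlet or at the end, in percent of the substrate put in, autumn
- amount of open intermediate at the outlet or at the end, in percent of the substrate put in, dusk

I began with the main step, the opening of substrate. At 3.00 h substrate read 60.7%, 62.4% and 60.9% for charges of 5.5 mM, 11 mM and 22 mM, so I treated it as first order, with an apparent rate of 0.162 h⁻¹. I followed one substrate molecule in a stirred tank and asked whether it opens before it leaves: rate times stay, over one plus rate times stay. For spring this gave 39.3%, the opening chance, and for dawn 66.0%. In a closed flask the share opened by 4.0 h is 47.6%. With this step by itself, my reckoning put the open intermediate at these amounts.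

Then I added capture. At 3.00 h product read 3.7% in the north run, at 3.9 mM of partner, and 7.2% in the south-west run, at 7.7 mM, after 0% at 1.00 h there, so I took it that partner first has to form the second intermediate. Partner is the limiting reagent, its 7.70 mM standing against 11 mM of substrate. In the south-west run at 4.00 h the readings put product at 27.1% of what had opened. Carrying that share over, I reckoned 28.6% for spring and 34.7% for dusk. Dawn's long stay put its capture share beyond what a 4.00 h run could tell me. In autumn the dose arrives on average 1.60 h late, longer than the 1.00 h at which the south-west run read 0% product, so I expected autumn above dusk.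

The rest I did not reckon as separate terms. The way back to substrate already lies inside a rate read over 4.00 h: the first hour gives 0.173 h⁻¹. Idle adduct counts as product.

The forecast named autumn best, with 26% for spring, 29% for dawn, 40% for autumn and 34% for dusk, and its ground for autumn was that “dosing delays the second intermediate”. For spring my figure stood above its own.

The flasks gave 26.4% in spring, 30.1% in dawn, 38.9% in autumn and 34.4% in dusk, so autumn came first.

    partner → second intermediate (k = 0.660 h⁻¹)
    partner + product ⇌ idle adduct, settled at all times (K = 120 L mol⁻¹)
    open intermediate + second intermediate → product (k = 27.0 L mol⁻¹ h⁻¹)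
    substrate ⇌ open intermediate (K = 2.70, k = 0.183 h⁻¹)

Spring's simulated substrate of 61.9% means 38.1% had opened, beside the opening chance of 39.3%. In dawn the opening chance is 66.0%, while simulated substrate of 39.0% leaves 61.0% opened, and of that 30.9% stands as product and 30.1% as open intermediate. Time can undo autumn's lead: left for 40.0 h instead of 4.0 h, autumn holds 23.6% rather than 38.9%, below the 30.1% of dawn.

Readings and results were computed with constants of no real substance, and the scatter is random.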